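## Structural features

The target 29 is a cis-fused 1,4,4a,5,8,8a-hexahydronaphthalen-1-one. Ring B (C1, C2, C3, C4, C4a, C8a) holds the C1 ketone and the tetrasubstituted C2=C3 alkene, which carries the C2 methyl ester and the C3 hexadecyl chain. Ring A (C4a, C5, C6, C7, C8, C8a) holds the trisubstituted C6=C7 alkene with the second hexadecyl chain on C6 and a methyl ester on each allylic carbon, C5 and C8. Four stereocentres stand in a row (C5, C4a, C8a, C8): the hydrogens on C8, C8a and C4a are mutually cis, and the C5 ester is trans to the C4a–C4 bond. The fragile sites are C5–H and C8–H (each α to an ester and allylic), C8a–H (α to the ketone, in a crowded all-cis C8/C8a/C4a triad) and the cross-conjugated β-keto ester of ring B. The real difficulty is to build this contiguous array beside two unfunctionalised chains and never expose it to strong base afterwards. The key step exploits the γ,δ-unsaturated carbonyl array O=C1–C8a–C8–C7=C6: read backwards through a [3,3] shift, it is an enolate of C1 tied through oxygen to C6, that is a six-membered lactone (O, C1, C8a, C4a, C5, C6) with the C7=C8 enoate on C6.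

## Logic of the disconnections

29 ⇒ 27 (through 28). Cut C2–C3 of ring B. C2 lies between two carbonyls and C3 becomes an alkyne carbon, so ring B closes by a cycloisomerisation that adds no atoms. Ring B, its alkene and the C3 chain all come from the arm already on C4a. The forward step must attack C3 through carbon (six-membered, not seven) on an internal alkyne, and the alkene shift must use a base too weak for C8a–H, C5–H or C8–H.

27 ⇒ 25. Cut C1–C2. A β-keto ester is an acid plus a malonate unit, and 25 has only one free acid among three carboxyl groups. The forward step must activate a hindered acid without epimerising C8a.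

25 ⇒ 22 (key). Cut C8–C8a, restore O–C6, return the alkene from C6=C7 to C7=C8. Ring A opens to a monocyclic lactone and two stereocentres (C8, C8a) are traded for one (C6). The forward step needs the alkenyl group cis to the C5 ester and trans to the arm, an E enoate, and enolisation at C8a only.

22 ⇒ 20 + 21. Cut C7=C8. The enoate is a vinyl group plus an acrylate, which keeps the Michael acceptor out of all earlier steps. The forward step must engage a vinyl group on a fully substituted carbon and leave the alkyne alone.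

20 ⇒ 18 ⇒ 16. Exchange the C5 carboxyl group, then cut C6–C7 and the lactone O–C1 bond. C6 becomes a ketone and C1 a methyl ester. The forward addition must be face-selective at C6 and must not enolise C5.

16 ⇒ 13 + 14. Cut C5–C6. C5 is the α-carbon of an imide and C6 an acyl chloride carbon. The auxiliary must set C5, and the product must hold that configuration.

13 ⇒ 10 + 11, and 10 ⇒ 9. Cut the N–acyl bond, then the methyl ester C–O bond. This leads to a prochiral cyclic anhydride, so C4a is set by a catalyst.

9 ⇒ 8 ⇒ 6 ⇒ 3 + 4, and 3 ⇒ 2 ⇒ 1. Rejoin the two carboxyl carbons as a ring alkene, then cut C3–C4 (sp–sp3). The forward sequence needs ozone to distinguish alkene from alkyne, and an SN2 reaction at a β-branched primary carbon.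

## Other disconnections considered

Alternative 1: The cut runs through C4a–C8a and C5–C6. In the forward step the pyranone A1, which carries an (E)-enoate on a tether from its 3-position, is heated; intramolecular [4+2] addition across positions 3 and 6 closes both rings, and the bridged lactone then loses its carboxyl bridge as gas to give the diene diester A2. In its favour: two rings and two C–C bonds in one base-free step, a convergent assembly, and a C4a/C5 relationship that follows stereospecifically from the enoate geometry. On that last point it is the better plan, since the chosen route needs an auxiliary and a chelate-controlled addition before C5 and C6 are secure. Against it: C8 and C8a emerge as sp2 carbons of a dienoate, so the two most delicate stereocentres must still be made by reducing one of two conjugated alkenes selectively. C1 arrives as a silyl ether and C2 without its ester, so oxidation and a C2 carboxylation next to an epimerisable C8a follow. Face selection rests on one remote silyloxy centre, and diene and dienophile are both electron-poor, which points to forcing temperatures. On mechanism the two plans are equally predictable. On step economy the key step of A1 to A2 is better, but the chosen plan is shorter overall because 25 already has all four stereocentres and every carbonyl at its final oxidation level.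

Alternative 2: The cut runs through C4a–C8a, C5–C6 and C7–C8. A zerovalent nickel phosphine catalyst couples the β-carbons of the tethered bis-enoate A3 (closing ring B), inserts the terminal alkyne A4 and reductively eliminates to the cis-fused bicycle A5. In its favour: three C–C bonds and both rings in one catalytic step from two simple pieces. In bond economy it is clearly the better plan, and A5 already has C5, C4a, C8a and C8 as sp3 centres, which makes it the equal of 25 in that respect. Against it: the orientation of alkyne insertion (chain on C6 or C7) is differentiated only by the distant silyl ether. The relative configuration of four centres depends on metallacycle geometry, which is much less predictable than a concerted shift. Alkyne oligomerisation and β-hydride loss compete. A5 still lacks the C2 ester and has C1 at the alcohol level, so the endgame (deprotection, oxidation, acylation at C2 of an enone) is longer and more basic than the endgame from 25.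

Alternative 3: The cut is C4a–C8a alone. The triene A6, assembled by Suzuki coupling with both terminal substituents pointing outward, is heated; disrotatory 6π closure gives the cyclohexadiene A7 with cis C4a and C8a substituents. In its favour: orbital symmetry fixes the cis relationship as reliably as the boat fixes C8/C8a in the chosen plan (equal on that point), the assembly is convergent, and the arm and the β-oxygenated ester chain set up the same ring B closure as in the chosen plan (equal endgame logic). Against it: A7 is a 1,3-diene in which C5 and C8 are sp2, so two stereocentres remain to be set by a formal 1,4-addition of hydrogen across a dienoate in the presence of an alkyne. The absolute sense depends on weak torquoselection from the silyloxy centre, and C1 must still be oxidised. The chosen plan sets all four centres before ring B is touched, and A7 is further from the target than 25.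

Key step: step 12

Remarks before the steps.
- Locants C1–C8a of 29 are used for the same atoms in every earlier compound.
- Structure check: 22 and 25 were re-derived from 29 (hexadecyl = C16, arm = octadec-2-ynyl, C4a R, C5 S, C6 S in 22; C8 R, C8a S in 25). An E enoate passing through the lactone-enforced boat correlates 22 with 25, so no structure needs correction.
- Design changes: 22 itself is kept. Two things are changed on the way to it and from it. First, C5 is carried as an acyl oxazolidinone while C5 and C6 are set, because a plain β-keto ester at that stage would be enolised by a Grignard reagent and would lose C5. Second, ring B is closed with a bulky cationic gold catalyst suited to an internal alkyne.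
- Assumption (step 6): the quinidine-derived catalyst is assumed to give the (S) half-ester; if the first run shows the opposite sense, the quinine-derived pseudoenantiomer (DHQ)2AQN is used.

## Steps

Step 1
Reactants: 1 cyclopent-3-ene-1-carboxylic acid
Product: 2 (cyclopent-3-en-1-yl)methanol
Conditions: LiAlH4, THF, 0 °C → rt
Reagents that add atoms: none
Why: Hydride reduction of the acid to the primary alcohol; the isolated ring alkene is inert to LiAlH4 and no stereocentre is involved.

Step 2
Reactants: 2 (cyclopent-3-en-1-yl)methanol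
Product: 3 4-(iodomethyl)cyclopent-1-ene
Conditions: I2, PPh3, imidazole, CH2Cl2, 0 °C → rt
Reagents that add atoms: iodine, II
Why: Appel-type iodination of a primary alcohol through the alkoxyphosphonium salt; the iodide is chosen because the β-branched carbon needs a good leaving group in step 3.

Step 3
Reactants: 3 4-(iodomethyl)cyclopent-1-ene; 4 heptadec-1-yne
Product: 6 4-(octadec-2-yn-1-yl)cyclopent-1-ene, via lithium heptadecynide 5 (not isolated)
Conditions: 4, n-BuLi, THF, −78 → 0 °C; then 3, DMPU, 0 °C → rt
Reagents that add atoms: none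
Why: SN2 alkylation of a lithium acetylide by a primary iodide in a dipolar cosolvent; it forms C3–C4 and puts the complete arm on the future C4a.

Step 4
Reactants: 6 4-(octadec-2-yn-1-yl)cyclopent-1-ene
Product: 8 3-(octadec-2-yn-1-yl)pentanedioic acid, via dialdehyde 7 (not isolated)
Conditions: O3, CH2Cl2/MeOH, −78 °C (Sudan red end point); Me2S; then NaClO2, NaH2PO4, 2-methylbut-2-ene, t-BuOH/H2O, rt
Reagents that add atoms: ozone, [O-][O+]=O; sodium chlorite, [Na+].[O-]Cl=O
Why: Ozonolysis followed by Pinnick oxidation; ozone attacks the cis ring alkene far faster than the internal alkyne, so titration to an indicator end point spares the arm. The ring CH becomes C4a and the two alkene carbons become the two carboxyl carbons.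

Step 5
Reactants: 8 3-(octadec-2-yn-1-yl)pentanedioic acid
Product: 9 4-(octadec-2-yn-1-yl)oxane-2,6-dione
Conditions: Ac2O, 80 °C; evaporate
Reagents that add atoms: none
Why: Cyclodehydration of a 3-substituted glutaric acid to its six-membered anhydride, a prochiral compound with two enantiotopic carbonyl groups.

Step 6
Reactants: 9 4-(octadec-2-yn-1-yl)oxane-2,6-dione
Product: 10 (3S)-3-(2-methoxy-2-oxoethyl)henicos-5-ynoic acid
Conditions: MeOH (10 equiv), hydroquinidine anthraquinone-1,4-diyl diether (DHQD)2AQN (0.3 equiv), Et2O, −30 °C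
Reagents that add atoms: methanol, CO
Why: Catalytic enantioselective alcoholysis of a prochiral anhydride; the cinchona base delivers methanol to one enantiotopic carbonyl, which sets C4a. The ester ends on the C8a–C1 side and the acid on the future C5 side.

Step 7
Reactants: 10 (3S)-3-(2-methoxy-2-oxoethyl)henicos-5-ynoic acid; 11 (4R)-4-benzyl-1,3-oxazolidin-2-one
Product: 13 methyl (3S)-3-{2-[(4R)-4-benzyl-2-oxo-1,3-oxazolidin-3-yl]-2-oxoethyl}henicos-5-ynoate, via mixed pivalic anhydride 12 (not isolated)
Conditions: t-BuCOCl, Et3N, THF, −20 °C; then 11, LiCl, 0 °C → rt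
Reagents that add atoms: none
Why: N-Acylation of the oxazolidinone by the mixed anhydride under LiCl/Et3N activation; the methyl ester is untouched and C4a has no acidic hydrogen.

Step 8
Reactants: 13 methyl (3S)-3-{2-[(4R)-4-benzyl-2-oxo-1,3-oxazolidin-3-yl]-2-oxoethyl}henicos-5-ynoate; 14 heptadecanoyl chloride
Product: 16 methyl (3R)-3-{(2S)-1-[(4R)-4-benzyl-2-oxo-1,3-oxazolidin-3-yl]-1,3-dioxononadecan-2-yl}henicos-5-ynoate, via lithium Z enolate 15 (not isolated)
Conditions: LiN(i-Pr)2, THF, −78 °C; then 14, −78 °C
Reagents that add atoms: none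
Why: Auxiliary-controlled C-acylation of an imide enolate: the imide is more acidic than the ester, gives the chelated Z enolate and is acylated on the face away from the benzyl group, which sets C5 (S). Allylic strain in the β-keto imide keeps C5–H in the carbonyl plane, so the new centre should not epimerise as it would in a β-keto ester.

Step 9
Reactants: 16 methyl (3R)-3-{(2S)-1-[(4R)-4-benzyl-2-oxo-1,3-oxazolidin-3-yl]-1,3-dioxononadecan-2-yl}henicos-5-ynoate
Product: 18 (4R)-4-benzyl-3-{[(2S,3S,4R)-2-ethenyl-2-hexadecyl-4-(octadec-2-yn-1-yl)-6-oxooxan-3-yl]carbonyl}-1,3-oxazolidin-2-one, via hydroxy ester 17 (not isolated)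
Conditions: CH2=CHMgBr, CH2Cl2/THF, −78 °C; aq NH4Cl; then PPTS (cat.), PhMe, 60 °C
Reagents that add atoms: vinylmagnesium bromide, C=C[Mg]Br
Why: Chelate-controlled Grignard addition: magnesium bridges the C6 ketone and the imide carbonyl and vinyl enters anti to the C4a branch on C5, which sets C6 (S) with the vinyl group cis to the C5 acyl group. The imide is not enolised because C5–H is held in the carbonyl plane, and mild acid then closes the δ-lactone by attack of the tertiary alcohol on the C1 methyl ester.

Step 10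
Reactants: 18 (4R)-4-benzyl-3-{[(2S,3S,4R)-2-ethenyl-2-hexadecyl-4-(octadec-2-yn-1-yl)-6-oxooxan-3-yl]carbonyl}-1,3-oxazolidin-2-one
Product: 20 methyl (2S,3S,4R)-2-ethenyl-2-hexadecyl-4-(octadec-2-yn-1-yl)-6-oxooxane-3-carboxylate, via carboxylic acid 19 (not isolated)
Conditions: LiOH, H2O2, THF/H2O, 0 °C; Na2SO3, then 1 M HCl; then Me3SiCHN2, MeOH/PhMe, 0 °C
Reagents that add atoms: hydrogen peroxide, OO; (trimethylsilyl)diazomethane, C[Si](C)(C)C=[N+]=[N-]
Why: Hydroperoxide cleaves the exocyclic imide carbonyl, the peracid is reduced to the acid and the acid is methylated under neutral conditions. C5–H is never removed, so neither epimerisation nor β-elimination of the lactone oxygen is expected.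

Step 11
Reactants: 20 methyl (2S,3S,4R)-2-ethenyl-2-hexadecyl-4-(octadec-2-yn-1-yl)-6-oxooxane-3-carboxylate; 21 methyl acrylate
Product: 22 methyl (2S,3S,4R)-2-hexadecyl-2-[(1E)-3-methoxy-3-oxoprop-1-en-1-yl]-4-(octadec-2-yn-1-yl)-6-oxooxane-3-carboxylate
Conditions: 21 (10 equiv), second-generation Hoveyda–Grubbs catalyst RuCl2(H2IMes)(=CH–C6H4-2-O-i-Pr) (5 mol%), CH2Cl2, 40 °C
Reagents that add atoms: none
Why: Cross-metathesis of a hindered vinyl group with an excess of acrylate, which gives the E enoate. The alkyne is internal and sits trans to the vinyl group across the lactone ring, which disfavours ring-closing enyne metathesis.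

Step 12
Reactants: 22 methyl (2S,3S,4R)-2-hexadecyl-2-[(1E)-3-methoxy-3-oxoprop-1-en-1-yl]-4-(octadec-2-yn-1-yl)-6-oxooxane-3-carboxylate
Product: 25 (1S,2R,5S,6R)-4-hexadecyl-2,5-bis(methoxycarbonyl)-6-(octadec-2-yn-1-yl)cyclohex-3-ene-1-carboxylic acid, via silyl ketene acetal 23 (not isolated), via silyl ester 24 (not isolated)
Conditions: t-BuMe2SiCl (3 equiv), KN(SiMe3)2 (1.3 equiv, added last), THF/PhMe, −78 °C → rt, then 80 °C; 1 M HCl, THF
Reagents that add atoms: none
Why: KN(SiMe3)2 removes a C8a proton of 22 (the unhindered lactone α-CH2) with the silyl chloride already present, so the enolate is O-silylated at once to the ketene acetal 23. On warming, 23 undergoes the [3,3] shift of an Ireland–Claisen rearrangement: C8a–C8 forms as C6–O breaks, giving the silyl ester 24, which is hydrolysed to 25 on work-up. The closest known type is the ring-contracting Ireland–Claisen rearrangement of 6-alkenyl δ-lactones and 6-alkenyl dioxanones through a boat. Ring A closes as a six-membered carbocycle by this sigmatropic shift; the two-atom tether C4a–C5 joins C8a to C6, so only the bicyclo[2.2.2]-like boat is attainable. At C8a the new bond forms on the lactone face that carries the alkenyl group (cis to the C5 ester, trans to the arm), which puts C1 cis to the arm, so this centre is controlled by C6. At C8 the E geometry keeps the ester away from C6 in the boat, so it ends cis to C1 and to the arm, and this centre is controlled by the alkene geometry. The step needs deprotonation at C8a and not at C5, which is secured by the tertiary, doubly flanked position of C5–H, and it needs silylation to outrun Michael closure onto C7, which is secured by the internal quench at −78 °C. The ester on the bond-forming allyl terminus slows the shift, hence the heating.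

Step 13
Reactants: 25 (1S,2R,5S,6R)-4-hexadecyl-2,5-bis(methoxycarbonyl)-6-(octadec-2-yn-1-yl)cyclohex-3-ene-1-carboxylic acid
Product: 27 dimethyl (1R,2S,3R,4S)-5-hexadecyl-2-(3-methoxy-3-oxopropanoyl)-3-(octadec-2-yn-1-yl)cyclohex-5-ene-1,4-dicarboxylate, via acyl imidazolide 26 (not isolated)
Conditions: (Im)2CO, THF, rt; then Mg(O2CCH2CO2Me)2, THF, 40 °C; 1 M HCl
Reagents that add atoms: magnesium bis(3-methoxy-3-oxopropanoate), [Mg+2].COC(=O)CC([O-])=O.COC(=O)CC([O-])=O
Why: The acid is activated as its acyl imidazolide and C-acylates the magnesium malonate half-ester with loss of CO2, which gives the β-keto ester under near-neutral conditions. The product rests as its magnesium chelate (deprotonated at C2), which protects C8a from enolisation.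

Step 14
Reactants: 27 dimethyl (1R,2S,3R,4S)-5-hexadecyl-2-(3-methoxy-3-oxopropanoyl)-3-(octadec-2-yn-1-yl)cyclohex-5-ene-1,4-dicarboxylate
Product: 29 trimethyl (4aR,5S,8R,8aS)-3,6-dihexadecyl-1-oxo-1,4,4a,5,8,8a-hexahydronaphthalene-2,5,8-tricarboxylate, via exocyclic alkene 28 (not isolated)
Conditions: [(t-Bu2P(2-biphenylyl))Au(NCMe)]SbF6 (5 mol%), CH2Cl2, rt; then Et3N (0.2 equiv), rt
Reagents that add atoms: none
Why: Conia-ene cyclisation: the cationic monovalent gold complex activates the alkyne and the enol carbon C2 adds anti at C3 (6-exo-dig), closing ring B as the exocyclic Z alkene 28. A trace of amine then moves the double bond to C2=C3 through the doubly stabilised dienolate, C2–H being far more acidic than C8a–H, C5–H or C8–H. No stereocentre is formed and the cis ring fusion is already in place.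

## Compound list

1 | cyclopent-3-ene-1-carboxylic acid | OC(=O)C1CC=CC1 | starting material
2 | (cyclopent-3-en-1-yl)methanol | OCC1CC=CC1 | intermediate
3 | 4-(iodomethyl)cyclopent-1-ene | ICC1CC=CC1 | intermediate
4 | heptadec-1-yne | C#CCCCCCCCCCCCCCCC | starting material
5 | lithium heptadec-1-yn-1-ide | [Li+].[C-]#CCCCCCCCCCCCCCCC | intermediate (not isolated)
6 | 4-(octadec-2-yn-1-yl)cyclopent-1-ene | C1=CCC(CC#CCCCCCCCCCCCCCCC)C1 | intermediate
7 | 3-(octadec-2-yn-1-yl)pentanedial | O=CCC(CC#CCCCCCCCCCCCCCCC)CC=O | intermediate (not isolated)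
8 | 3-(octadec-2-yn-1-yl)pentanedioic acid | OC(=O)CC(CC#CCCCCCCCCCCCCCCC)CC(=O)O | intermediate
9 | 4-(octadec-2-yn-1-yl)oxane-2,6-dione | O=C1CC(CC#CCCCCCCCCCCCCCCC)CC(=O)O1 | intermediate
10 | (3S)-3-(2-methoxy-2-oxoethyl)henicos-5-ynoic acid | OC(=O)C[C@H](CC#CCCCCCCCCCCCCCCC)CC(=O)OC | intermediate
11 | (4R)-4-benzyl-1,3-oxazolidin-2-one | O=C1N[C@H](Cc2ccccc2)CO1 | starting material
12 | (3R)-3-(2-methoxy-2-oxoethyl)henicos-5-ynoic 2,2-dimethylpropanoic anhydride | CC(C)(C)C(=O)OC(=O)C[C@H](CC#CCCCCCCCCCCCCCCC)CC(=O)OC | intermediate (not isolated)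
13 | methyl (3S)-3-{2-[(4R)-4-benzyl-2-oxo-1,3-oxazolidin-3-yl]-2-oxoethyl}henicos-5-ynoate | COC(=O)C[C@@H](CC#CCCCCCCCCCCCCCCC)CC(=O)N1[C@H](Cc2ccccc2)COC1=O | intermediate
14 | heptadecanoyl chloride | CCCCCCCCCCCCCCCCC(=O)Cl | starting material
15 | lithium (Z)-enolate of 13 (C4a and O− cis on the enolate double bond) | [Li+].COC(=O)C[C@@H](CC#CCCCCCCCCCCCCCCC)/C=C(\[O-])N1[C@H](Cc2ccccc2)COC1=O | intermediate (not isolated)
16 | methyl (3R)-3-{(2S)-1-[(4R)-4-benzyl-2-oxo-1,3-oxazolidin-3-yl]-1,3-dioxononadecan-2-yl}henicos-5-ynoate | COC(=O)C[C@@H](CC#CCCCCCCCCCCCCCCC)[C@H](C(=O)N1[C@H](Cc2ccccc2)COC1=O)C(=O)CCCCCCCCCCCCCCCC | intermediate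
17 | methyl (3R)-3-{(2S,3S)-1-[(4R)-4-benzyl-2-oxo-1,3-oxazolidin-3-yl]-3-ethenyl-3-hydroxy-1-oxononadecan-2-yl}henicos-5-ynoate | COC(=O)C[C@@H](CC#CCCCCCCCCCCCCCCC)[C@H](C(=O)N1[C@H](Cc2ccccc2)COC1=O)[C@](O)(CCCCCCCCCCCCCCCC)C=C | intermediate (not isolated)
18 | (4R)-4-benzyl-3-{[(2S,3S,4R)-2-ethenyl-2-hexadecyl-4-(octadec-2-yn-1-yl)-6-oxooxan-3-yl]carbonyl}-1,3-oxazolidin-2-one | O=C1C[C@@H](CC#CCCCCCCCCCCCCCCC)[C@H](C(=O)N2[C@H](Cc3ccccc3)COC2=O)[C@](CCCCCCCCCCCCCCCC)(C=C)O1 | intermediate
19 | (2S,3S,4R)-2-ethenyl-2-hexadecyl-4-(octadec-2-yn-1-yl)-6-oxooxane-3-carboxylic acid | O=C1C[C@@H](CC#CCCCCCCCCCCCCCCC)[C@H](C(=O)O)[C@](CCCCCCCCCCCCCCCC)(C=C)O1 | intermediate (not isolated)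
20 | methyl (2S,3S,4R)-2-ethenyl-2-hexadecyl-4-(octadec-2-yn-1-yl)-6-oxooxane-3-carboxylate | O=C1C[C@@H](CC#CCCCCCCCCCCCCCCC)[C@H](C(=O)OC)[C@](CCCCCCCCCCCCCCCC)(C=C)O1 | intermediate
21 | methyl acrylate (methyl prop-2-enoate) | C=CC(=O)OC | starting material
22 | methyl (2S,3S,4R)-2-hexadecyl-2-[(1E)-3-methoxy-3-oxoprop-1-en-1-yl]-4-(octadec-2-yn-1-yl)-6-oxooxane-3-carboxylate | O=C1C[C@@H](CC#CCCCCCCCCCCCCCCC)[C@H](C(=O)OC)[C@](CCCCCCCCCCCCCCCC)(/C=C/C(=O)OC)O1 | intermediate (key-step precursor)
23 | methyl (2S,3S,4R)-6-[(tert-butyldimethylsilyl)oxy]-2-hexadecyl-2-[(1E)-3-methoxy-3-oxoprop-1-en-1-yl]-4-(octadec-2-yn-1-yl)-3,4-dihydro-2H-pyran-3-carboxylate | CC(C)(C)[Si](C)(C)OC1=C[C@@H](CC#CCCCCCCCCCCCCCCC)[C@H](C(=O)OC)[C@](CCCCCCCCCCCCCCCC)(/C=C/C(=O)OC)O1 | intermediate (not isolated)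
24 | tert-butyldimethylsilyl ester of 25 | CCCCCCCCCCCCCCCCC1=C[C@@H](C(=O)OC)[C@@H](C(=O)O[Si](C)(C)C(C)(C)C)[C@@H](CC#CCCCCCCCCCCCCCCC)[C@@H]1C(=O)OC | intermediate (not isolated)
25 | (1S,2R,5S,6R)-4-hexadecyl-2,5-bis(methoxycarbonyl)-6-(octadec-2-yn-1-yl)cyclohex-3-ene-1-carboxylic acid | CCCCCCCCCCCCCCCCC1=C[C@@H](C(=O)OC)[C@@H](C(=O)O)[C@@H](CC#CCCCCCCCCCCCCCCC)[C@@H]1C(=O)OC | intermediate (key-step product)
26 | acyl imidazolide of 25 | CCCCCCCCCCCCCCCCC1=C[C@@H](C(=O)OC)[C@@H](C(=O)n2ccnc2)[C@@H](CC#CCCCCCCCCCCCCCCC)[C@@H]1C(=O)OC | intermediate (not isolated)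
27 | dimethyl (1R,2S,3R,4S)-5-hexadecyl-2-(3-methoxy-3-oxopropanoyl)-3-(octadec-2-yn-1-yl)cyclohex-5-ene-1,4-dicarboxylate | CCCCCCCCCCCCCCCCC1=C[C@@H](C(=O)OC)[C@@H](C(=O)CC(=O)OC)[C@@H](CC#CCCCCCCCCCCCCCCC)[C@@H]1C(=O)OC | intermediate
28 | trimethyl (4aR,5S,8R,8aS)-6-hexadecyl-3-[(Z)-hexadecylidene]-1-oxo-1,2,3,4,4a,5,8,8a-octahydronaphthalene-2,5,8-tricarboxylate (C2 enolisable, not defined) | CCCCCCCCCCCCCCCCC1=C[C@@H](C(=O)OC)[C@H]2C(=O)C(C(=O)OC)/C(=C\CCCCCCCCCCCCCCC)C[C@H]2[C@@H]1C(=O)OC | intermediate (not isolated)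
29 | trimethyl (4aR,5S,8R,8aS)-3,6-dihexadecyl-1-oxo-1,4,4a,5,8,8a-hexahydronaphthalene-2,5,8-tricarboxylate | CCCCCCCCCCCCCCCCC1=C[C@@H](C(=O)OC)[C@H]2C(=O)C(C(=O)OC)=C(CCCCCCCCCCCCCCCC)C[C@H]2[C@@H]1C(=O)OC | target

## Step count and weakest steps

Total: 14 steps. Longest linear sequence: 14 steps (1 to 29); 4, 11, 14 and 21 are bought.

Step 12 (key step). The most likely failure is ring closure of the potassium enolate onto C7 before it is silylated. A second is a sluggish shift, because the ester sits on the bond-forming allyl terminus, which leaves time for loss of the lactone oxygen by β-elimination. The fallback moves the rearrangement ahead of the ester. It sets out from 20: cross-metathesis with allyl tert-butyldimethylsilyl ether should give the (E)-allylic silyl ether lactone F1, whose alkene is neither a Michael acceptor nor deactivated. The same ring contraction then gives the acid F2, and the malonate homologation of step 13 gives the β-keto ester F3. HF·pyridine frees the alcohol F4, and oxidation with TEMPO and PhI(OAc)2 in wet acetonitrile gives the acid F5. Me3SiCHN2 brings the route back at 27.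

Step 9. The most likely failures are enolisation of the ketone on its hexadecyl side by the basic Grignard reagent, and loss of chelate control, which would give poor facial selectivity at C6. The fallback uses a non-basic π-nucleophile under a defined chelate. It sets out from 16: TiCl4 and allyltrimethylsilane (Sakurai allylation, CH2Cl2, −78 °C), followed by the lactonisation of step 9, should give the allyl lactone imide F6. The auxiliary is removed as in step 10 through the acid F7 to the methyl ester F8. RuHCl(CO)(PPh3)3 in toluene at 80 °C moves the terminal alkene one position, and no further past the quaternary C6, to the (E)-propenyl lactone F9. Cross-metathesis with 21 as in step 11 comes back at 22.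

Step 10. The most likely failure is slow attack at the exocyclic carbonyl, which is flanked by the quaternary C6 and the branched C4a, so that opening of the oxazolidinone ring or of the lactone competes. The fallback carries the auxiliary further and removes it when C6 has become trigonal. It sets out from 18: cross-metathesis with 21 gives the enoate lactone imide F10, and the ring contraction of step 12 gives the acid imide F11; the imide also keeps C5–H non-acidic during that step. MeOMgBr (from MeMgBr and MeOH, 0 °C) then exchanges the auxiliary for methoxide and comes back at 25.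

Step 11. The most likely failures are engagement of the internal alkyne by the ruthenium carbene (enyne metathesis) and poor turnover at a vinyl group on a fully substituted carbon. The fallback is an olefination without a metal carbene. It sets out from 20: ozonolysis to the Sudan red end point and Me2S give the aldehyde F12, which has no α-hydrogen and cannot epimerise, and Ph3P=CHCO2Me in toluene comes back at 22 with E geometry.

Step 14. The most likely failures are attack of the enol oxygen at C3 in place of C2, closure at the distal alkyne carbon to a seven-membered ring, and low reactivity of the internal alkyne. The fallback lets the carboxyl group hydrate the alkyne before the homologation. It sets out from 25: Ph3PAuCl/AgOTf should give the (Z)-enol lactone F13 by 6-exo-dig addition of the acid, and dilute aqueous acid opens it to the keto acid F14. The imidazolide and magnesium malonate sequence of step 13 gives the keto β-keto ester F15, and piperidinium acetate in toluene closes ring B by Knoevenagel condensation, coming back at 29.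

## Further compounds

F1 | step 12 | methyl (2S,3S,4R)-2-[(1E)-3-[(tert-butyldimethylsilyl)oxy]prop-1-en-1-yl]-2-hexadecyl-4-(octadec-2-yn-1-yl)-6-oxooxane-3-carboxylate | O=C1C[C@@H](CC#CCCCCCCCCCCCCCCC)[C@H](C(=O)OC)[C@](CCCCCCCCCCCCCCCC)(/C=C/CO[Si](C)(C)C(C)(C)C)O1
F2 | step 12 | (1S,2R,5S,6R)-2-{[(tert-butyldimethylsilyl)oxy]methyl}-4-hexadecyl-5-(methoxycarbonyl)-6-(octadec-2-yn-1-yl)cyclohex-3-ene-1-carboxylic acid | CCCCCCCCCCCCCCCCC1=C[C@@H](CO[Si](C)(C)C(C)(C)C)[C@@H](C(=O)O)[C@@H](CC#CCCCCCCCCCCCCCCC)[C@@H]1C(=O)OC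
F3 | step 12 | β-keto ester from F2 (C8a bears C(=O)CH2CO2Me, C8 bears CH2OSi(t-Bu)Me2; 4aR,5S,8R,8aS in target locants) | CCCCCCCCCCCCCCCCC1=C[C@@H](CO[Si](C)(C)C(C)(C)C)[C@@H](C(=O)CC(=O)OC)[C@@H](CC#CCCCCCCCCCCCCCCC)[C@@H]1C(=O)OC
F4 | step 12 | primary alcohol from F3 (C8 bears CH2OH) | CCCCCCCCCCCCCCCCC1=C[C@@H](CO)[C@@H](C(=O)CC(=O)OC)[C@@H](CC#CCCCCCCCCCCCCCCC)[C@@H]1C(=O)OC
F5 | step 12 | carboxylic acid from F4 (C8 bears CO2H) | CCCCCCCCCCCCCCCCC1=C[C@@H](C(=O)O)[C@@H](C(=O)CC(=O)OC)[C@@H](CC#CCCCCCCCCCCCCCCC)[C@@H]1C(=O)OC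
F6 | step 9 | (4R)-4-benzyl-3-{[(2S,3S,4R)-2-hexadecyl-4-(octadec-2-yn-1-yl)-6-oxo-2-(prop-2-en-1-yl)oxan-3-yl]carbonyl}-1,3-oxazolidin-2-one | O=C1C[C@@H](CC#CCCCCCCCCCCCCCCC)[C@H](C(=O)N2[C@H](Cc3ccccc3)COC2=O)[C@](CCCCCCCCCCCCCCCC)(CC=C)O1
F7 | step 9 | (2S,3S,4R)-2-hexadecyl-4-(octadec-2-yn-1-yl)-6-oxo-2-(prop-2-en-1-yl)oxane-3-carboxylic acid | O=C1C[C@@H](CC#CCCCCCCCCCCCCCCC)[C@H](C(=O)O)[C@](CCCCCCCCCCCCCCCC)(CC=C)O1
F8 | step 9 | methyl (2S,3S,4R)-2-hexadecyl-4-(octadec-2-yn-1-yl)-6-oxo-2-(prop-2-en-1-yl)oxane-3-carboxylate | O=C1C[C@@H](CC#CCCCCCCCCCCCCCCC)[C@H](C(=O)OC)[C@](CCCCCCCCCCCCCCCC)(CC=C)O1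
F9 | step 9 | methyl (2S,3S,4R)-2-hexadecyl-4-(octadec-2-yn-1-yl)-6-oxo-2-[(1E)-prop-1-en-1-yl]oxane-3-carboxylate | O=C1C[C@@H](CC#CCCCCCCCCCCCCCCC)[C@H](C(=O)OC)[C@](CCCCCCCCCCCCCCCC)(/C=C/C)O1
F10 | step 10 | methyl (2E)-3-[(2S,3S,4R)-3-{[(4R)-4-benzyl-2-oxo-1,3-oxazolidin-3-yl]carbonyl}-2-hexadecyl-4-(octadec-2-yn-1-yl)-6-oxooxan-2-yl]prop-2-enoate | O=C1C[C@@H](CC#CCCCCCCCCCCCCCCC)[C@H](C(=O)N2[C@H](Cc3ccccc3)COC2=O)[C@](CCCCCCCCCCCCCCCC)(/C=C/C(=O)OC)O1
F11 | step 10 | ring A acid with the C5 carboxyl as (4R)-4-benzyl-2-oxo-1,3-oxazolidin-3-yl imide (C8 CO2Me, C8a CO2H; 4aS,5S,8R,8aS in target locants) | CCCCCCCCCCCCCCCCC1=C[C@@H](C(=O)OC)[C@@H](C(=O)O)[C@@H](CC#CCCCCCCCCCCCCCCC)[C@@H]1C(=O)N2[C@H](Cc3ccccc3)COC2=O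
F12 | step 11 | methyl (2R,3S,4R)-2-formyl-2-hexadecyl-4-(octadec-2-yn-1-yl)-6-oxooxane-3-carboxylate | O=C1C[C@@H](CC#CCCCCCCCCCCCCCCC)[C@H](C(=O)OC)[C@](CCCCCCCCCCCCCCCC)(C=O)O1
F13 | step 14 | cis-fused (Z)-enol lactone: dimethyl (4aR,5S,8R,8aS)-6-hexadecyl-3-[(Z)-hexadecylidene]-1-oxo-3,4,4a,5,8,8a-hexahydro-1H-isochromene-5,8-dicarboxylate | CCCCCCCCCCCCCCCCC1=C[C@@H](C(=O)OC)[C@H]2C(=O)O/C(=C\CCCCCCCCCCCCCCC)C[C@H]2[C@@H]1C(=O)OC
F14 | step 14 | (1S,2R,5S,6R)-4-hexadecyl-2,5-bis(methoxycarbonyl)-6-(2-oxooctadecyl)cyclohex-3-ene-1-carboxylic acid | CCCCCCCCCCCCCCCCC1=C[C@@H](C(=O)OC)[C@@H](C(=O)O)[C@@H](CC(=O)CCCCCCCCCCCCCCCC)[C@@H]1C(=O)OC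
F15 | step 14 | dimethyl (1R,2S,3R,4S)-5-hexadecyl-2-(3-methoxy-3-oxopropanoyl)-3-(2-oxooctadecyl)cyclohex-5-ene-1,4-dicarboxylate | CCCCCCCCCCCCCCCCC1=C[C@@H](C(=O)OC)[C@@H](C(=O)CC(=O)OC)[C@@H](CC(=O)CCCCCCCCCCCCCCCC)[C@@H]1C(=O)OC
A1 | alternative 1 | methyl 6-hexadecyl-2-oxo-3-[(2Z,5E)-1-[(tert-butyldimethylsilyl)oxy]-3-hexadecyl-7-methoxy-7-oxohepta-2,5-dien-1-yl]-2H-pyran-4-carboxylate | O=c1oc(CCCCCCCCCCCCCCCC)cc(C(=O)OC)c1[C@H](O[Si](C)(C)C(C)(C)C)/C=C(CCCCCCCCCCCCCCCC)\C/C=C/C(=O)OC
A2 | alternative 1 | bicyclic diene diester with C6=C7 and C8=C8a in ring A, C1 silyl ether and C2=C3 in ring B | CCCCCCCCCCCCCCCCC1=CC(C(=O)OC)=C2[C@H](O[Si](C)(C)C(C)(C)C)C=C(CCCCCCCCCCCCCCCC)C[C@H]2[C@@H]1C(=O)OC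
A3 | alternative 2 | dimethyl (2E,5Z,8E)-4-[(tert-butyldimethylsilyl)oxy]-6-hexadecyldeca-2,5,8-trienedioate | COC(=O)/C=C/[C@H](O[Si](C)(C)C(C)(C)C)/C=C(CCCCCCCCCCCCCCCC)\C/C=C/C(=O)OC
A4 | alternative 2 | octadec-1-yne | C#CCCCCCCCCCCCCCCCC
A5 | alternative 2 | cis-fused bicycle with C1 silyl ether, C2=C3 in ring B and C6=C7 in ring A | CCCCCCCCCCCCCCCCC1=C[C@@H](C(=O)OC)[C@H]2[C@H](O[Si](C)(C)C(C)(C)C)C=C(CCCCCCCCCCCCCCCC)C[C@H]2[C@@H]1C(=O)OC
A6 | alternative 3 | open triene (C4a=C5, C6=C7 cis-linked, C8=C8a) with the arm on C4a and the silyloxy ester chain on C8a, both outward | CCCCCCCCCCCCCCCC#CC/C=C(C(=O)OC)/C(CCCCCCCCCCCCCCCC)=C\C(C(=O)OC)=C\[C@H](O[Si](C)(C)C(C)(C)C)CC(=O)OC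
A7 | alternative 3 | ring A cyclohexa-1,3-diene diester with cis C4a and C8a substituents | CCCCCCCCCCCCCCCCC1=C(C(=O)OC)[C@H](CC#CCCCCCCCCCCCCCCC)[C@H]([C@H](O[Si](C)(C)C(C)(C)C)CC(=O)OC)C(C(=O)OC)=C1
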